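The ten-membered ring is disconnected at C1–C10 and reconnected at C3–C8: ring carbons C3–C8, with the C4 methyl, the Z-C4=C5 bond, the C6 oxygen and C7 carrying C11–C13, are the cyclohexene ring of (S)-carvone, so only the four-carbon bridge C2–C1–C10–C9 has to be inserted. An anionic oxy-Cope shift of a tertiary 1-ethynyl-2-propenyl cyclohexenol does this in one operation: C1–C10 forms, C3–C8 breaks, and the cyclodecatrienone emerges with the C3 carbonyl, the C1=C2 enone and the C8=C9 olefin in place. The precursor is the 4-silyloxy-6-(E)-propenyl carveol from carvone, carrying the ethynyl group on the carbinol carbon, cis to the propenyl group.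

Key step: step 6

Assumption: six-membered compounds carry cyclohexenone numbering and ten-membered compounds germacrane numbering (C3 = carvone carbonyl carbon, C14 on C10, C15 on C4), β is the ring face bearing C11 at C7 and C14 at C10; the acetylide is taken to add axially, anti to the isopropenyl group, so the carbinol has ethynyl cis to propenyl, from which the chair-like shift can only give the 8Z olefin, and the β-oxygens at C8 and C9 are therefore set by two backside displacements; the side-chain acid is made in steps 16–18.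

Step 1
Reactants: 1 (S)-(+)-carvone
Product: 3 (4R,5S)-4-hydroxy-2-methyl-5-(prop-1-en-2-yl)cyclohex-2-en-1-one, via trimethylsilyl dienol ether 2 (not isolated)
Conditions: MeMgBr, FeCl3 (5 mol %), Et2O, −20 °C; TMSCl, Et3N, DMPU; then mCPBA, hexane/CH2Cl2, −20 °C; aq. citric acid
Reagents that add atoms: meta-chloroperoxybenzoic acid (mCPBA), O=C(OO)c1cccc(Cl)c1
Why: Iron-catalysed γ-deprotonation gives the through-conjugated dienolate, and its silyl dienol ether undergoes a vinylogous Rubottom oxidation at C4 (C2 is blocked by its methyl group), the peracid attacking C3=C4 anti to the adjacent isopropenyl group so that the new hydroxyl is trans to it (4R).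

Step 2
Reactants: 3 (4R,5S)-4-hydroxy-2-methyl-5-(prop-1-en-2-yl)cyclohex-2-en-1-one
Product: 4 (4R,5S)-4-(tert-butyldimethylsilyloxy)-2-methyl-5-(prop-1-en-2-yl)cyclohex-2-en-1-one
Conditions: TBSCl, imidazole, DMF, rt
Reagents that add atoms: tert-butyldimethylsilyl chloride, CC(C)(C)[Si](C)(C)Cl
Why: Silyl ether formation on the secondary allylic alcohol protects the future C6 oxygen through the enolate, acetylide and alkoxide steps.

Step 3
Reactants: 4 (4R,5S)-4-(tert-butyldimethylsilyloxy)-2-methyl-5-(prop-1-en-2-yl)cyclohex-2-en-1-one; 5 allyl bromide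
Product: 7 (4R,5S,6R)-6-allyl-4-(tert-butyldimethylsilyloxy)-2-methyl-5-(prop-1-en-2-yl)cyclohex-2-en-1-one, via lithium enolate 6 (not isolated)
Conditions: LiN(iPr)2, THF, −78 °C; then 5, DMPU, −78 to −40 °C
Reagents that add atoms: none
Why: Kinetic deprotonation occurs at C6 and the cross-conjugated enolate is alkylated (enolate allylation) on the face anti to the neighbouring isopropenyl group, giving the all-trans 4,5,6-array (6R).

Step 4
Reactants: 7 (4R,5S,6R)-6-allyl-4-(tert-butyldimethylsilyloxy)-2-methyl-5-(prop-1-en-2-yl)cyclohex-2-en-1-one; 8 ethynyltrimethylsilane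
Product: 9 (1S,4R,5S,6R)-6-allyl-4-(tert-butyldimethylsilyloxy)-2-methyl-5-(prop-1-en-2-yl)-1-[(trimethylsilyl)ethynyl]cyclohex-2-en-1-ol
Conditions: 8, n-BuLi, THF, −78 °C; CeCl3, −78 °C; then 7; aq. NH4Cl
Reagents that add atoms: none
Why: The weakly basic cerium acetylide (organocerium 1,2-addition) adds to the enolisable enone without deprotonation and enters axially, anti to the C5 isopropenyl group of the all-equatorial half-chair, which places the alkyne cis to the C6 side chain.

Step 5
Reactants: 9 (1S,4R,5S,6R)-6-allyl-4-(tert-butyldimethylsilyloxy)-2-methyl-5-(prop-1-en-2-yl)-1-[(trimethylsilyl)ethynyl]cyclohex-2-en-1-ol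
Product: 11 (1R,4R,5S,6R)-4-(tert-butyldimethylsilyloxy)-1-ethynyl-2-methyl-6-[(E)-prop-1-enyl]-5-(prop-1-en-2-yl)cyclohex-2-en-1-ol, via silylalkyne 10 (not isolated)
Conditions: RuHCl(CO)(PPh3)3 (5 mol %), toluene, 80 °C; then K2CO3 (cat.), MeOH, rt
Reagents that add atoms: none
Why: Ruthenium hydride-catalysed olefin isomerisation moves only the monosubstituted allyl double bond into the favoured (E)-propenyl position, the more substituted olefins and the silyl-capped alkyne being poor partners for insertion, and K2CO3/MeOH then removes the alkynyl silyl group (protodesilylation).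

Step 6
Reactants: 11 (1R,4R,5S,6R)-4-(tert-butyldimethylsilyloxy)-1-ethynyl-2-methyl-6-[(E)-prop-1-enyl]-5-(prop-1-en-2-yl)cyclohex-2-en-1-ol
Product: 14 (1Z,4Z,6R,7S,8Z)-6-(tert-butyldimethylsilyloxy)germacra-1,4,8,11(13)-tetraen-3-one (C10 epimers), via potassium alkoxide 12 (not isolated), via potassium allenolate 13 (not isolated)
Conditions: KN(SiMe3)2 (1.05 equiv), 18-crown-6, THF, 0 °C to rt; then aq. NH4Cl, −78 °C
Reagents that add atoms: none
Why: Deprotonation gives alkoxide 12, which undergoes an anion-accelerated [3,3] sigmatropic shift (alkynyl anionic oxy-Cope rearrangement; closest known type: ring expansion of 1-alkynyl- or 1-alkenyl-2-alkenylcyclohexanols to cyclodecenones) in which the alkyne terminus bonds to the propenyl terminus (C1–C10) while the ring bond C3–C8 breaks, and the cyclic allenolate 13 is protonated at C2 to the conjugated cis enone. The ten-membered ring is closed by four-carbon ring expansion through a six-centre chair-like transition state, not by end-to-end cyclisation, so no dilution is needed. No stereocentre of the target is created: C6 and C7 pass through untouched and the C10 methine forms as a mixture that is erased in step 9 (for the same reason any Z-propenyl or 1E-enone isomer converges). The C8=C9 geometry is fixed by the substrate, because with the silyloxy, isopropenyl and propenyl groups equatorial and the ethynyl group axial, C7 must lie axial on the six-centre array and the olefin is formed Z. The step needs the hydroxyl to be deprotonated without touching the far less acidic alkyne C–H (one equivalent of KN(SiMe3)2) and the exocyclic enyne to react in preference to the ring C4=C5 bond, which is secured because that π bond is orthogonal to the breaking C3–C8 bond. Loss of acetylide from 12 is the competing path and is held back by running the crown-ether-activated alkoxide at or below room temperature.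

Step 7
Reactants: 14 (1Z,4Z,6R,7S,8Z)-6-(tert-butyldimethylsilyloxy)germacra-1,4,8,11(13)-tetraen-3-one
Product: 16 (4Z,6R,7S,8Z)-6-(tert-butyldimethylsilyloxy)-1-hydroxygermacra-4,8,11(13)-trien-3-one (C1/C10 epimers), via boryl ketone 15 (not isolated)
Conditions: B2pin2, CuCl (5 mol %), Xantphos (5 mol %), NaOtBu (10 mol %), MeOH, THF, rt; then NaBO3·4H2O, THF/H2O, rt
Reagents that add atoms: sodium perborate tetrahydrate (NaBO3·4H2O), O[B-]1(O)OO[B-](O)(O)OO1.[Na+].[Na+]
Why: Copper-catalysed conjugate borylation of the enone followed by perborate oxidation is a formal hydration that places oxygen at C1, the unhindered cis-disubstituted C1=C2 bond reacting in preference to the α-methyl-substituted C4=C5 enone while the isolated olefins are inert, and the new C1 carbinol centre is irrelevant because it is oxidised next.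

Step 8
Reactants: 16 (4Z,6R,7S,8Z)-6-(tert-butyldimethylsilyloxy)-1-hydroxygermacra-4,8,11(13)-trien-3-one
Product: 17 (4Z,6R,7S,8Z)-6-(tert-butyldimethylsilyloxy)germacra-4,8,11(13)-triene-1,3-dione (C10 epimers)
Conditions: Dess–Martin periodinane, CH2Cl2, 0 °C to rt
Reagents that add atoms: none
Why: Dess–Martin oxidation converts the β-hydroxy ketone into the 1,3-diketone under non-basic conditions that avoid retro-aldol cleavage and migration of the C8=C9 bond.

Step 9
Reactants: 17 (4Z,6R,7S,8Z)-6-(tert-butyldimethylsilyloxy)germacra-4,8,11(13)-triene-1,3-dione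
Product: 20 (4Z,6R,7S,8Z,10R)-6-(tert-butyldimethylsilyloxy)-3,10-epoxygermacra-2,4,8,11(13)-tetraen-1-one (bridged 3(2H)-furanone), via dilithium dianion 18 (not isolated), via hydroxy diketone 19 (not isolated)
Conditions: LiN(iPr)2 (2.3 equiv), THF, −78 to −30 °C; 2-(phenylsulfonyl)-3-phenyloxaziridine, −78 °C; aq. NH4Cl; then TsOH·H2O (cat.), CH2Cl2, rt
Reagents that add atoms: 2-(phenylsulfonyl)-3-phenyloxaziridine, O=S(=O)(c1ccccc1)N1OC1c1ccccc1
Why: The dianion of the 1,3-diketone is hydroxylated at its terminal carbon C10, the only enolisable α' position because C4 is sp2 (Davis enolate oxidation), and acid then closes the α'-hydroxy-1,3-diketone onto the C3 carbonyl with loss of water to the 3(2H)-furanone, the only ring size available; the oxidant is expected to reach the trigonal C10 from the ring periphery, which with the C14 methyl turned outward is the α face (10R), but no neighbouring stereocentre secures this choice.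

Step 10
Reactants: 20 (4Z,6R,7S,8Z,10R)-6-(tert-butyldimethylsilyloxy)-3,10-epoxygermacra-2,4,8,11(13)-tetraen-1-one
Product: 21 (4Z,6R,7S,8Z,10R)-6-(tert-butyldimethylsilyloxy)-12-hydroxy-3,10-epoxygermacra-2,4,8,11(13)-tetraen-1-one
Conditions: SeO2 (0.3 equiv), t-BuOOH, CH2Cl2, rt
Reagents that add atoms: tert-butyl hydroperoxide, CC(C)(C)OO (terminal oxygen source, transferred through selenium dioxide, O=[Se]=O)
Why: Selenium dioxide allylic oxidation (ene reaction then [2,3] shift) hydroxylates the methyl group of the 1,1-disubstituted isopropenyl unit in preference to the methine positions of the conjugated or cis-disubstituted ring olefins, and any enal formed by over-oxidation converges in step 12.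

Step 11
Reactants: 21 (4Z,6R,7S,8Z,10R)-6-(tert-butyldimethylsilyloxy)-12-hydroxy-3,10-epoxygermacra-2,4,8,11(13)-tetraen-1-one
Product: 22 (4Z,6R,7S,8Z,10R)-6,12-dihydroxy-3,10-epoxygermacra-2,4,8,11(13)-tetraen-1-one
Conditions: HF·pyridine, THF/pyridine, 0 °C to rt
Reagents that add atoms: none
Why: Fluoride-mediated desilylation under buffered, non-basic conditions frees the C6 hydroxyl without disturbing the furanone or the skipped C8=C9 olefin.

Step 12
Reactants: 22 (4Z,6R,7S,8Z,10R)-6,12-dihydroxy-3,10-epoxygermacra-2,4,8,11(13)-tetraen-1-one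
Product: 24 (4Z,6R,7S,8Z,10R)-3,10-epoxy-1-oxogermacra-2,4,8,11(13)-tetraen-12,6-olide, via lactol 23 (not isolated)
Conditions: TEMPO (20 mol %), PhI(OAc)2 (2.5 equiv), CH2Cl2, rt
Reagents that add atoms: none
Why: The nitroxyl-catalysed oxidation takes the primary allylic alcohol selectively to the enal, which the C6 hydroxyl traps as lactol 23 that is oxidised on to the α-methylene γ-lactone (oxidative lactonisation of a 1,4-diol), the trans ring fusion following from the C6 and C7 configurations already present.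

Step 13
Reactants: 24 (4Z,6R,7S,8Z,10R)-3,10-epoxy-1-oxogermacra-2,4,8,11(13)-tetraen-12,6-olide
Product: 25 (4Z,6R,7S,8R,9R,10R)-3,10:8α,9α-diepoxy-1-oxogermacra-2,4,11(13)-trien-12,6-olide
Conditions: mCPBA, CH2Cl2, 0 °C
Reagents that add atoms: meta-chloroperoxybenzoic acid (mCPBA), O=C(OO)c1cccc(Cl)c1
Why: Prilezhaev epoxidation takes place at the only electron-rich olefin left (C8=C9; the dienone, vinylogous-ester and acrylate double bonds are deactivated) and from the outer face of the folded bicycle, the one not covered by the furanone ring, which is the α face, trans to the C7–C11 bond in the ring sense.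

Step 14
Reactants: 25 (4Z,6R,7S,8R,9R,10R)-3,10:8α,9α-diepoxy-1-oxogermacra-2,4,11(13)-trien-12,6-olide
Product: 26 (4Z,6R,7S,8S,9R,10R)-8β-acetoxy-9α-hydroxy-3,10-epoxy-1-oxogermacra-2,4,11(13)-trien-12,6-olide
Conditions: AcOH, CsOAc, 50 °C
Reagents that add atoms: acetic acid, CC(=O)O
Why: Buffered acetolysis opens the epoxide by backside attack of acetate (SN2-type epoxide opening) at C8 and not at C9, which is neopentyl-like and flanked by the electron-poor quaternary C10, so inversion places the C8 oxygen on the β face (8S) and leaves the 9α-hydroxyl.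

Step 15
Reactants: 26 (4Z,6R,7S,8S,9R,10R)-8β-acetoxy-9α-hydroxy-3,10-epoxy-1-oxogermacra-2,4,11(13)-trien-12,6-olide
Product: 29 (4Z,6R,7R,8S,9S,10R)-9β-acetoxy-8β-hydroxy-3,10-epoxy-1-oxogermacra-2,4,11(13)-trien-12,6-olide, via triflate 27 (not isolated), via acetoxonium triflate 28 (not isolated)
Conditions: Tf2O, pyridine, CH2Cl2, −20 to 0 °C; then H2O, MeCN, rt
Reagents that add atoms: water, O
Why: The 9α-triflate is displaced by the antiperiplanar 8β-acetate (Winstein neighbouring-group participation) to the cis-fused acetoxonium ion, which inverts C9 to β (9S), and hydrolysis through the hemi-orthoester should release the less hindered O8 as the free hydroxyl and leave the acetate on O9 (kinetic orthoester-type opening); the C7 descriptor changes only because of the priority switch at C8.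

Step 16
Reactants: 30 tert-butyl acrylate; 31 acetaldehyde
Product: 32 tert-butyl 3-hydroxy-2-methylenebutanoate (racemic)
Conditions: DABCO (20 mol %), 1,4-dioxane/H2O, rt
Reagents that add atoms: none
Why: The Morita–Baylis–Hillman reaction joins the acrylate α-carbon to the aldehyde and gives the α-methylene β-hydroxy ester directly.

Step 17
Reactants: 32 tert-butyl 3-hydroxy-2-methylenebutanoate
Product: 34 tert-butyl (E)-2-(acetoxymethyl)but-2-enoate, via secondary acetate 33 (not isolated)
Conditions: Ac2O, Et3N, DMAP (cat.), CH2Cl2, 0 °C; then DABCO (20 mol %), THF, 60 °C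
Reagents that add atoms: acetic anhydride, CC(=O)OC(C)=O
Why: Acetylation followed by DABCO-catalysed 1,3-transposition of the Baylis–Hillman acetate (SN2' addition of the amine, then return of acetate) gives the thermodynamically favoured primary allylic acetate with the ester trans to the methyl group, as in tiglates.

Step 18
Reactants: 34 tert-butyl (E)-2-(acetoxymethyl)but-2-enoate
Product: 35 (E)-2-(acetoxymethyl)but-2-enoic acid
Conditions: TFA, CH2Cl2, rt
Reagents that add atoms: none
Why: Acidolysis of the tert-butyl ester (loss of isobutene through the tert-butyl cation) leaves the primary acetate and the olefin geometry untouched.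

Step 19
Reactants: 29 (4Z,6R,7R,8S,9S,10R)-9β-acetoxy-8β-hydroxy-3,10-epoxy-1-oxogermacra-2,4,11(13)-trien-12,6-olide; 35 (E)-2-(acetoxymethyl)but-2-enoic acid
Product: 37 CNP0325609.1 (4Z,6R,7S,8S,9S,10R)-9-acetoxy-8-[(E)-2-(acetoxymethyl)but-2-enoyloxy]-3,10-epoxy-1-oxogermacra-2,4,11(13)-trien-12,6-olide, via mixed anhydride 36 (not isolated)
Conditions: 35, 2,4,6-trichlorobenzoyl chloride, Et3N, toluene, rt; then 29, DMAP, 0 °C to rt
Reagents that add atoms: none
Why: Yamaguchi esterification through the preformed mixed anhydride acylates the remaining secondary C8 hydroxyl at low temperature, which should keep acylation faster than acetyl migration from O9, and neither the α-methylene lactone nor the furanone reacts with the acylating agent.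

Compound list
1 | (S)-(+)-carvone | CC1=CC[C@H](C(C)=C)CC1=O | starting material
2 | (5R)-2-methyl-5-(prop-1-en-2-yl)-1-(trimethylsilyloxy)cyclohexa-1,3-diene | CC1=C(O[Si](C)(C)C)C[C@@H](C(C)=C)C=C1 | intermediate (not isolated)
3 | (4R,5S)-4-hydroxy-2-methyl-5-(prop-1-en-2-yl)cyclohex-2-en-1-one (OH trans to isopropenyl) | O=C1C(C)=C[C@@H](O)[C@H](C(C)=C)C1 | intermediate
4 | (4R,5S)-4-(tert-butyldimethylsilyloxy)-2-methyl-5-(prop-1-en-2-yl)cyclohex-2-en-1-one | O=C1C(C)=C[C@@H](O[Si](C)(C)C(C)(C)C)[C@H](C(C)=C)C1 | intermediate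
5 | allyl bromide | C=CCBr | starting material
6 | lithium enolate of 4 (O–C1=C6) | [Li+].[O-]C1=C[C@@H](C(C)=C)[C@H](O[Si](C)(C)C(C)(C)C)C=C1C | intermediate (not isolated)
7 | (4R,5S,6R)-6-allyl-4-(tert-butyldimethylsilyloxy)-2-methyl-5-(prop-1-en-2-yl)cyclohex-2-en-1-one (all-trans) | O=C1C(C)=C[C@@H](O[Si](C)(C)C(C)(C)C)[C@H](C(C)=C)[C@H]1CC=C | intermediate
8 | ethynyltrimethylsilane | C#C[Si](C)(C)C | starting material
9 | (1S,4R,5S,6R)-6-allyl-4-(tert-butyldimethylsilyloxy)-2-methyl-5-(prop-1-en-2-yl)-1-[(trimethylsilyl)ethynyl]cyclohex-2-en-1-ol (alkyne cis to allyl) | C[Si](C)(C)C#C[C@@]1(O)C(C)=C[C@@H](O[Si](C)(C)C(C)(C)C)[C@H](C(C)=C)[C@H]1CC=C | intermediate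
10 | (1S,4R,5S,6R)-4-(tert-butyldimethylsilyloxy)-2-methyl-6-[(E)-prop-1-enyl]-5-(prop-1-en-2-yl)-1-[(trimethylsilyl)ethynyl]cyclohex-2-en-1-ol | C[Si](C)(C)C#C[C@@]1(O)C(C)=C[C@@H](O[Si](C)(C)C(C)(C)C)[C@H](C(C)=C)[C@H]1/C=C/C | intermediate (not isolated)
11 | (1R,4R,5S,6R)-4-(tert-butyldimethylsilyloxy)-1-ethynyl-2-methyl-6-[(E)-prop-1-enyl]-5-(prop-1-en-2-yl)cyclohex-2-en-1-ol (ethynyl cis to propenyl, trans to isopropenyl) | C#C[C@@]1(O)C(C)=C[C@@H](O[Si](C)(C)C(C)(C)C)[C@H](C(C)=C)[C@H]1/C=C/C | intermediate (key-step precursor)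
12 | potassium alkoxide of 11 | [K+].C#C[C@@]1([O-])C(C)=C[C@@H](O[Si](C)(C)C(C)(C)C)[C@H](C(C)=C)[C@H]1/C=C/C | intermediate (not isolated)
13 | potassium (4Z,6R,7S,8Z)-6-(tert-butyldimethylsilyloxy)germacra-1,2,4,8,11(13)-pentaen-3-olate (cyclic allenolate) | [K+].CC(C)(C)[Si](C)(C)O[C@@H]1/C=C(/C)C([O-])=C=CC(C)/C=C\[C@H]1C(C)=C | intermediate (not isolated)
14 | (1Z,4Z,6R,7S,8Z)-6-(tert-butyldimethylsilyloxy)germacra-1,4,8,11(13)-tetraen-3-one (C10 epimers) | CC(C)(C)[Si](C)(C)O[C@@H]1/C=C(/C)C(=O)/C=C\C(C)/C=C\[C@H]1C(C)=C | intermediate (key-step product)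
15 | (4Z,6R,7S,8Z)-6-(tert-butyldimethylsilyloxy)-1-(4,4,5,5-tetramethyl-1,3,2-dioxaborolan-2-yl)germacra-4,8,11(13)-trien-3-one | CC(C)(C)[Si](C)(C)O[C@@H]1/C=C(/C)C(=O)CC(B2OC(C)(C)C(C)(C)O2)C(C)/C=C\[C@H]1C(C)=C | intermediate (not isolated)
16 | (4Z,6R,7S,8Z)-6-(tert-butyldimethylsilyloxy)-1-hydroxygermacra-4,8,11(13)-trien-3-one (C1/C10 epimers) | CC(C)(C)[Si](C)(C)O[C@@H]1/C=C(/C)C(=O)CC(O)C(C)/C=C\[C@H]1C(C)=C | intermediate
17 | (4Z,6R,7S,8Z)-6-(tert-butyldimethylsilyloxy)germacra-4,8,11(13)-triene-1,3-dione (C10 epimers) | CC(C)(C)[Si](C)(C)O[C@@H]1/C=C(/C)C(=O)CC(=O)C(C)/C=C\[C@H]1C(C)=C | intermediate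
18 | dilithium dianion of 17 (O–C3=C2–C1(O)=C10) | [Li+].[Li+].CC(C)(C)[Si](C)(C)O[C@@H]1/C=C(/C)C([O-])=CC([O-])=C(C)/C=C\[C@H]1C(C)=C | intermediate (not isolated)
19 | (4Z,6R,7S,8Z,10R)-6-(tert-butyldimethylsilyloxy)-10-hydroxygermacra-4,8,11(13)-triene-1,3-dione | CC(C)(C)[Si](C)(C)O[C@@H]1/C=C(/C)C(=O)CC(=O)[C@](C)(O)/C=C\[C@H]1C(C)=C | intermediate (not isolated)
20 | (4Z,6R,7S,8Z,10R)-6-(tert-butyldimethylsilyloxy)-3,10-epoxygermacra-2,4,8,11(13)-tetraen-1-one | CC(C)(C)[Si](C)(C)O[C@@H]1/C=C(/C)C2=CC(=O)[C@](C)(O2)/C=C\[C@H]1C(C)=C | intermediate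
21 | (4Z,6R,7S,8Z,10R)-6-(tert-butyldimethylsilyloxy)-12-hydroxy-3,10-epoxygermacra-2,4,8,11(13)-tetraen-1-one | CC(C)(C)[Si](C)(C)O[C@@H]1/C=C(/C)C2=CC(=O)[C@](C)(O2)/C=C\[C@H]1C(=C)CO | intermediate
22 | (4Z,6R,7S,8Z,10R)-6,12-dihydroxy-3,10-epoxygermacra-2,4,8,11(13)-tetraen-1-one | O[C@@H]1/C=C(/C)C2=CC(=O)[C@](C)(O2)/C=C\[C@H]1C(=C)CO | intermediate
23 | 6,12-lactol of the 12-aldehyde derived from 22 (C12 epimers) | C=C1C(O)O[C@@H]2/C=C(/C)C3=CC(=O)[C@](C)(O3)/C=C\[C@@H]12 | intermediate (not isolated)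
24 | (4Z,6R,7S,8Z,10R)-3,10-epoxy-1-oxogermacra-2,4,8,11(13)-tetraen-12,6-olide | C=C1C(=O)O[C@@H]2/C=C(/C)C3=CC(=O)[C@](C)(O3)/C=C\[C@@H]12 | intermediate
25 | (4Z,6R,7S,8R,9R,10R)-3,10:8α,9α-diepoxy-1-oxogermacra-2,4,11(13)-trien-12,6-olide | C=C1C(=O)O[C@@H]2/C=C(/C)C3=CC(=O)[C@](C)(O3)[C@@H]4O[C@@H]4[C@@H]12 | intermediate
26 | (4Z,6R,7S,8S,9R,10R)-8β-acetoxy-9α-hydroxy-3,10-epoxy-1-oxogermacra-2,4,11(13)-trien-12,6-olide | C=C1C(=O)O[C@@H]2/C=C(/C)C3=CC(=O)[C@](C)(O3)[C@H](O)[C@@H](OC(C)=O)[C@@H]12 | intermediate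
27 | 9α-trifluoromethanesulfonate of 26 | C=C1C(=O)O[C@@H]2/C=C(/C)C3=CC(=O)[C@](C)(O3)[C@H](OS(=O)(=O)C(F)(F)F)[C@@H](OC(C)=O)[C@@H]12 | intermediate (not isolated)
28 | 8β,9β-(2-methyl-1,3-dioxolan-2-ylium) triflate (acetoxonium ion) | C=C1C(=O)O[C@@H]2/C=C(/C)C3=CC(=O)[C@](C)(O3)[C@H]4O[C+](C)O[C@H]4[C@@H]12.[O-]S(=O)(=O)C(F)(F)F | intermediate (not isolated)
29 | (4Z,6R,7R,8S,9S,10R)-9β-acetoxy-8β-hydroxy-3,10-epoxy-1-oxogermacra-2,4,11(13)-trien-12,6-olide | C=C1C(=O)O[C@@H]2/C=C(/C)C3=CC(=O)[C@](C)(O3)[C@@H](OC(C)=O)[C@@H](O)[C@@H]12 | intermediate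
30 | tert-butyl acrylate | C=CC(=O)OC(C)(C)C | starting material
31 | acetaldehyde | CC=O | starting material
32 | tert-butyl 3-hydroxy-2-methylenebutanoate (racemic) | CC(O)C(=C)C(=O)OC(C)(C)C | intermediate
33 | tert-butyl 3-acetoxy-2-methylenebutanoate | CC(OC(C)=O)C(=C)C(=O)OC(C)(C)C | intermediate (not isolated)
34 | tert-butyl (E)-2-(acetoxymethyl)but-2-enoate | CC(C)(C)OC(=O)/C(=C/C)COC(C)=O | intermediate
35 | (E)-2-(acetoxymethyl)but-2-enoic acid | OC(=O)/C(=C/C)COC(C)=O | intermediate
36 | (E)-2-(acetoxymethyl)but-2-enoic 2,4,6-trichlorobenzoic anhydride | O=C(OC(=O)/C(=C/C)COC(C)=O)c1c(Cl)cc(Cl)cc1Cl | intermediate (not isolated)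
37 | CNP0325609.1, (4Z,6R,7S,8S,9S,10R)-9-acetoxy-8-[(E)-2-(acetoxymethyl)but-2-enoyloxy]-3,10-epoxy-1-oxogermacra-2,4,11(13)-trien-12,6-olide | C=C1C(=O)O[C@@H]2/C=C(/C)C3=CC(=O)[C@](C)(O3)[C@@H](OC(C)=O)[C@@H](OC(=O)/C(=C/C)COC(C)=O)[C@@H]12 | target

Total step count: 19. Longest linear sequence: 16 steps (steps 1–15 and 19); steps 16–18 make the side-chain acid.

Steps most likely to fail

1. Step 9 (C10 hydroxylation). Oxygen may be transferred to the wrong face of the trigonal C10 of the ring dianion (poor facial selectivity), or to C8 of the extended enolate. The fallback sets out from 17 and returns at 20. Double soft enolisation of 17 with TMSOTf/Et3N should give the 1,3-bis(trimethylsilyloxy)diene F1. Shi epoxidation of its terminal, most electron-rich C1=C10 enol-ether bond (KHSO5, K2CO3 buffer, the fructose-derived ketone catalyst in whichever enantiomeric form delivers oxygen to the α face) replaces substrate control by reagent control. Mild acid work-up should give hydroxy diketone 19, which TsOH closes to 20.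

2. Step 14 (epoxide acetolysis). Acid-assisted ionisation of the medium-ring epoxide may lead to transannular participation or hydride shift, or backside attack on the concave face may be too slow and allow opening at C9. The fallback sets out from 24 and returns at 26. OsO4 (cat.) with N-methylmorpholine N-oxide should dihydroxylate C8=C9 from the same outer face to the 8α,9α-diol F2. SO2Cl2/Et3N converts it into the cyclic sulfate F3. CsOAc in DMF then opens the far better leaving group by SN2 attack at C8 under non-acidic conditions, giving the cesium 8β-acetoxy 9α-sulfate F4. Brief treatment with catalytic H2SO4 in moist THF hydrolyses the sulfate monoester to 26.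

3. Step 6 (key step). The propargylic alkoxide may fragment by loss of acetylide, or the strained cyclic allenolate may suffer proton transfer or oligomerisation before the quench. The fallback sets out from 7 and returns at 16, using the classical divinyl variant. CH2=CHMgBr/CeCl3 should add to 7 with the same facial sense to give the vinyl carbinol F5. RuHCl(CO)(PPh3)3 moves the allyl double bond to give the propenyl compound F6. KH/18-crown-6 effects the anionic oxy-Cope shift to the ring-expanded C3 enolate, which is trapped with TMSCl as the silyl enol ether F7. Saegusa–Ito oxidation with Pd(OAc)2 should give the C1=C2 enone as 14 and/or its 1E isomer F8, and both are converted by the conditions of step 7 into 16.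

Further compounds
F1 | step 9 | (4Z,6R,7S,8Z)-6-(tert-butyldimethylsilyloxy)-1,3-bis(trimethylsilyloxy)germacra-1(10),2,4,8,11(13)-pentaene | CC(C)(C)[Si](C)(C)O[C@@H]1/C=C(/C)C(O[Si](C)(C)C)=CC(O[Si](C)(C)C)=C(C)/C=C\[C@H]1C(C)=C
F2 | step 14 | (4Z,6R,7R,8R,9R,10R)-8α,9α-dihydroxy-3,10-epoxy-1-oxogermacra-2,4,11(13)-trien-12,6-olide | C=C1C(=O)O[C@@H]2/C=C(/C)C3=CC(=O)[C@](C)(O3)[C@H](O)[C@H](O)[C@@H]12
F3 | step 14 | 8α,9α-cyclic sulfate of F2 | C=C1C(=O)O[C@@H]2/C=C(/C)C3=CC(=O)[C@](C)(O3)[C@@H]4OS(=O)(=O)O[C@@H]4[C@@H]12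
F4 | step 14 | cesium 8β-acetoxy-3,10-epoxy-1-oxogermacra-2,4,11(13)-trien-12,6-olid-9α-yl sulfate | C=C1C(=O)O[C@@H]2/C=C(/C)C3=CC(=O)[C@](C)(O3)[C@H](OS(=O)(=O)[O-])[C@@H](OC(C)=O)[C@@H]12.[Cs+]
F5 | step 6 | (4R,5S,6R)-6-allyl-4-(tert-butyldimethylsilyloxy)-2-methyl-5-(prop-1-en-2-yl)-1-vinylcyclohex-2-en-1-ol (vinyl cis to allyl) | C=C[C@@]1(O)C(C)=C[C@@H](O[Si](C)(C)C(C)(C)C)[C@H](C(C)=C)[C@H]1CC=C
F6 | step 6 | (4R,5S,6R)-4-(tert-butyldimethylsilyloxy)-2-methyl-6-[(E)-prop-1-enyl]-5-(prop-1-en-2-yl)-1-vinylcyclohex-2-en-1-ol | C=C[C@@]1(O)C(C)=C[C@@H](O[Si](C)(C)C(C)(C)C)[C@H](C(C)=C)[C@H]1/C=C/C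
F7 | step 6 | (4Z,6R,7S,8Z)-6-(tert-butyldimethylsilyloxy)-3-(trimethylsilyloxy)germacra-2,4,8,11(13)-tetraene | CC(C)(C)[Si](C)(C)O[C@@H]1/C=C(/C)C(O[Si](C)(C)C)=CCC(C)/C=C\[C@H]1C(C)=C
F8 | step 6 | (1E,4Z,6R,7S,8Z)-6-(tert-butyldimethylsilyloxy)germacra-1,4,8,11(13)-tetraen-3-one | CC(C)(C)[Si](C)(C)O[C@@H]1/C=C(/C)C(=O)/C=C/C(C)/C=C\[C@H]1C(C)=C
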